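## The problem

1. Target **15** is one ten-membered carbocycle. Its atoms are numbered C1 (carbinol carbon esterified by vanillic acid), C2 (methylene), C3 (methyl-bearing) and C4 joined by a Z double bond, C5 and C6 (methylenes), C7 (methyl-bearing) and C8 joined by a second Z double bond, C9 (free allylic carbinol) and C10 (isopropyl-bearing, bonded to C1).
2. A ten-membered ring is among the hardest to close end to end, and an open-chain precursor would also need two Z trisubstituted alkenes, each a stereoselective olefination problem of its own.
3. The three stereocentres are contiguous, C1 (R), C10 (S) and C9 (S); the two oxygens are 1,3-syn and the isopropyl group lies on the same ring face as both.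
4. C10 sits between the two oxygenated carbons, so at the 1,9-dione level it epimerises freely and can be set together with C1 in one dynamic reduction. C1 and C10 are then the only resident centres that can help or oppose the later reduction at C9.
5. The oxygens must end up differentiated, ester on C1 and free hydroxyl on C9, which rules out any passage through an unprotected 1,9-diol.
6. Fragile points are:
   - the C9 allylic alcohol (ionisation under acid, with transannular attack by the 1,5-diene);
   - the syn hydroxy ester (1,3-acyl shift under base);
   - the free phenol;
   - the skipped C3=C4 alkene beside a C1 carbonyl (conjugation);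
   - the β-hydroxy and β-acyloxy ketones met on the way (retro-aldol, elimination).
7. The enabling feature is that atoms C2 to C9, with both cis alkenes and both methyl groups, are the eight-membered ring of 1,5-dimethylcycloocta-1,5-diene, while C10 and C1 with the isopropyl group are the two carbons of isopropylketene. Inserting that unit between C9 and C2 gives the ring, the alkene geometry and the 1,3-dioxygen pattern in one operation.

## Retrosynthesis

**15 ⇒ 14.** The phenolic O–Si bond is cut. Unprotected vanillic acid cannot be activated without self-condensation, so the phenol travels as a tert-butyldimethylsilyl ether. Buffered fluoride removes it near neutrality, which the hydroxy ester and the allylic alcohol of **15** need. The forward step must be chemoselective and non-basic.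

**14 ⇒ 13.** The C9–H bond is cut, returning the carbinol to the C9 enone. Cutting the ester first would lead to a 1,9-diol with no reliable way to acylate only the C1 hydroxyl. Keeping C9 as a ketone while C1 is esterified solves the differentiation by oxidation state. The forward step must be a clean 1,2-reduction with hydride delivered to the Re face of C9 under catalyst control.

**13 ⇒ 9 + 12.** The ester C–O bond is cut, giving ketol **9** and silyl-protected vanillic acid **12**. Acid **12** comes from vanillic acid **10** through the doubly silylated **11**. The forward coupling must be mild enough that **9** does not undergo retro-aldol cleavage and **13** does not lose its β-acyloxy group.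

**9 ⇒ 8.** The C1–H bond is cut. In 1,3-dione **8** the stereocentre C10 is labile and the two carbonyls differ (C1 isolated, C9 conjugated). One enantioselective reduction at C1 under dynamic kinetic resolution therefore sets C1 and C10 together. Dione **8** has no fixed stereocentre, so it is much simpler than **9**. The forward step needs carbonyl selectivity, face selectivity and fast epimerisation at C10.

**8 ⇒ 4 + 6 (through 7).** This is the key disconnection. Bonds C1–C2 and C10–C9 are cut and the C9–C2 bond is restored, so **8** becomes the eight-membered silyl trienol ether **4** plus isopropylketene **6**, made from 3-methylbutanoyl chloride **5**. The forward link is the fused cyclobutanone **7**. The neighbouring cuts are a C1–C10 acylation or a ring-closing olefination. Both need an open chain with the two Z alkenes already built and a direct ten-membered closure. This cut borrows both alkenes from a commercial ring and forms the medium ring by opening a bicycle. The forward step needs site-selective attack at C2 of **4** and regioselective opening of **7** along the shared bond.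

**4 ⇒ 2 (through 3).** The O–Si bond is cut. Dienone **2** is deprotonated at the methylene that is both α′ to the carbonyl and allylic (target C2), giving lithium trienolate **3**, which is silylated on oxygen. No other position has this double activation, so kinetic control should suffice.

**2 ⇒ 1.** The C9 carbonyl is returned to a methylene. Diene **1** has a twofold axis, so the two ring methylenes next to a CH= terminus are equivalent and either gives **2**. The forward allylic oxidation must prefer these positions over the methylenes next to the methyl-bearing carbons and must stop after one oxidation.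

## Roads not taken

**Alternative 1: allylstannane–aldehyde closure of the C10–C1 bond.**
- Cut: the C10–C1 bond. The open-chain stannyl aldehyde A1 carries the C9 silyl ether and a 2-methylallylstannane.
- Forward step: BF3·OEt2 activates the C1 aldehyde, the stannane attacks through C10 with loss of tin from the terminal carbon, and the ring closes to A2 with C1 and C10 set and an isopropenyl group on C10.
- Merits: the ring-closing reaction type is known. One bond formation creates two stereocentres with C9 as relay. A2 already has a free C1 hydroxyl and a protected C9 oxygen, so the vanillate could be attached without any ketone reduction of uncertain facial outcome. In this respect it is better than the chosen plan.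
- Weak points:
  - A1 needs both Z trisubstituted alkenes made by olefination.
  - A1 holds a β,γ-unsaturated aldehyde prone to conjugation beside an acid-sensitive allylstannane.
  - The closure is a direct ten-membered cyclisation, and the syn/anti and facial outcome of an allyl transfer across a forming medium ring is hard to predict.
  - The isopropenyl group must be hydrogenated selectively beside two trisubstituted alkenes.
  - C9 must be set earlier by a separate asymmetric step.
- Comparison: the chosen plan sets against this its brevity, both alkenes taken from a commodity ring, and a ring formed by fragmentation. It pays with an unprecedented key step and a catalyst-controlled C9 reduction.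

**Alternative 2: [2,3]-Wittig contraction of a thirteen-membered diallylic ether.**
- Cut: the C9–C10 bond, restoring an O–C bond to the isopropenyl terminus, which leads to the macrocyclic ether A3.
- Forward step: sec-butyllithium deprotonates the ether carbon C9, and the [2,3] shift forms C9–C10 and contracts the ring to carbocycle A4 (free C9 hydroxyl, C1 para-methoxybenzyl ether, C10 isopropenyl).
- Merits: ring contraction avoids direct medium-ring closure. The five-membered transition state can relay the C1 configuration to C10 and C9, which is a more orderly flow of stereochemical information than two independent catalytic reductions.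
- Weak points:
  - A3 needs a macro-etherification and already contains three defined alkenes.
  - The two oxygen-flanked allylic positions compete for deprotonation.
  - A4 has the oxygens the wrong way round (C9 free, C1 protected). Protection of C9, removal of the benzyl ether, acylation and deprotection must follow, and so must the selective isopropenyl hydrogenation.
- Comparison: the chosen plan needs no protecting group on the ring and about half the operations. It has to accept that its stereocentres come from reagent control and not from an internal relay.

**Alternative 3: Grob fragmentation of a hydroazulene.**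
- Cut: the C3=C4 alkene and the C9 carbonyl are traced back to a C3–C9 bond and a C4 mesylate in the bicyclic hydroxy mesylate A5.
- Forward step: potassium tert-butoxide ionises the tertiary C9 alcohol, and the C3–C9 bond breaks anti to the C4–O bond, giving enone A6 with the Z C3=C4 alkene.
- Merits: the fragmentation is stereospecific and well known. Like the chosen plan it forms the ten-membered ring by cleaving a shared bond. A6 is the para-methoxybenzyl analogue of **13** with C1 and C10 already fixed, so it needs no enzyme. In precedent it is the safer ring-forming step.
- Weak points: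
  - A5 carries five stereocentres, two of them adjacent and fully substituted, and three are destroyed in the fragmentation.
  - A6 is a β-alkoxy ketone formed under strong base and can eliminate.
  - The benzyl ether must be exchanged for the vanillate.
  - The C9 reduction problem remains exactly as in the chosen plan.
- Comparison: the chosen plan reaches the same kind of enone in five steps from commodity chemicals. That is what it sets against the better precedent of this route.

Key step: step 3

Assumption: commercial 1,5-dimethylcycloocta-1,5-diene contains its 1,6-dimethyl isomer; it is taken to be removed by fractional distillation before step 1 (otherwise the isomeric enones are separated after step 1).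
Assumption: the ketoreductase of step 4 is the hit of a commercial enzyme panel screened for the (9R,10R) ketol; no single enzyme is specified.

## Route

Step 1
Reactants: 1 (1Z,5Z)-1,5-dimethylcycloocta-1,5-diene
Product: 2 (2Z,6Z)-3,7-dimethylcycloocta-2,6-dien-1-one
Conditions: CrO3, 3,5-dimethylpyrazole, CH2Cl2, −20 °C, stopped at partial conversion; 1 recovered
Reagents that add atoms: chromium trioxide, O=[Cr](=O)=O
Why: Allylic oxidation with the CrO3–3,5-dimethylpyrazole complex turns the ring methylene next to the CH= terminus of a trisubstituted alkene into a ketone without moving the double bond, so the β-methyl enone should result; the two such methylenes of 1 are related by the twofold axis and give the same product, and partial conversion limits attack on the second alkene.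

Step 2
Reactants: 2 (2Z,6Z)-3,7-dimethylcycloocta-2,6-dien-1-one
Product: 4 trimethyl{[(1E,3Z,7Z)-3,7-dimethylcycloocta-1,3,7-trien-1-yl]oxy}silane, via lithium trienolate 3 (not isolated)
Conditions: LiN(iPr)2, THF, −78 °C; Me3SiCl, −78 → 0 °C; pentane, filtration, concentrated cold and used at once
Reagents that add atoms: chlorotrimethylsilane, C[Si](C)(C)Cl
Why: Kinetic enolisation of an enone with a lithium amide removes the α′ proton, here at the ring methylene C8 of 2 (target C2), which is also allylic to the second alkene, and O-silylation gives the silyl enol ether with the new double bond between target C9 and C2; the two ring alkenes stay where they are, and the conjugated triene is kept cold to avoid electrocyclisation.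

Step 3
Reactants: 4 trimethyl{[(1E,3Z,7Z)-3,7-dimethylcycloocta-1,3,7-trien-1-yl]oxy}silane; 5 3-methylbutanoyl chloride
Product: 8 (4Z,8Z)-5,9-dimethyl-2-(propan-2-yl)cyclodeca-4,8-diene-1,3-dione, via isopropylketene 6 (not isolated), via fused siloxycyclobutanone 7 (not isolated)
Conditions: 5 by syringe pump, Et3N, CH2Cl2, 0 °C → rt; MeOH (destroys excess 5); then Bu4NF, THF, 0 °C; aq NH4Cl
Reagents that add atoms: none
Why: Proposed new method: Et3N dehydrochlorinates 5 to isopropylketene 6, the enol ether carbon C2 of 4 attacks the ketene carbonyl carbon (future C1), and the zwitterion, whose cation sits on siloxy-bearing C9 beside the enolate terminus C10, collapses by 4-exo-trig closure (C10 to C9) to the cis-fused siloxycyclobutanone 7, an asynchronous [2+2] cycloaddition. Fluoride then frees the C9 alkoxide, which opens by retro-aldol cleavage of the shared C9–C2 bond, so the ten-membered ring is formed by fragmentation of the bicycle and not by cyclisation, driven by loss of four-ring strain, by the C1 dienolate conjugated with C3=C4 and by the new C9 enone. The closest known reaction type is the [2+2] cycloaddition of dichloroketene with silyl enol ethers followed by dechlorination and retro-aldol opening to two-carbon-enlarged cyclic 1,3-diones; a monoalkylketene, a conjugated silyl trienol ether and opening in the same flask lie outside it. No stereocentre needs control, since C9 and C2 of 7 lose their configuration on opening and C10 of 8, flanked by two carbonyl groups, stays labile for step 4. Site selectivity for C2 over the vinylogous C4 is expected because the twisted eight-membered triene leaves C9=C2 a nearly isolated enol ether and because only attack at C2 places the cation next to C10 for immediate closure. Cycloaddition must outrun ketene dimerisation, which is why 5 is added slowly to 4 and the base. Opening toward C2 and not toward C10 is favoured by the better-stabilised dienolate, and proton transfer from the acidic C10–H to C2 stores the product as the 1,3-diketonate, which keeps C3=C4 out of conjugation. Both Z ring alkenes are those of the eight-membered ring and are not touched.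

Step 4
Reactants: 8 (4Z,8Z)-5,9-dimethyl-2-(propan-2-yl)cyclodeca-4,8-diene-1,3-dione
Product: 9 (2Z,6Z,9R,10R)-9-hydroxy-3,7-dimethyl-10-(propan-2-yl)cyclodeca-2,6-dien-1-one
Conditions: NADPH-dependent ketoreductase (panel hit), NADP+ (cat.), iPrOH, phosphate buffer pH 7, DMSO cosolvent, 30 °C
Reagents that add atoms: none
Why: Ketoreductase reduction of a 2-alkyl-1,3-diketone under dynamic kinetic resolution: C10 epimerises quickly through the diketone enol at pH 7, and the enzyme should reduce only the (10R) dione, only at the unconjugated C1 carbonyl (C9 of this name) and on its Si face. This sets target C1 (R) and C10 with the isopropyl group cis to the new hydroxyl in one step; the ketol no longer epimerises under these neutral conditions.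

Step 5
Reactants: 10 4-hydroxy-3-methoxybenzoic acid (vanillic acid)
Product: 12 4-{[tert-butyl(dimethyl)silyl]oxy}-3-methoxybenzoic acid, via bis-silylated vanillic acid 11 (not isolated)
Conditions: tBuMe2SiCl, imidazole, DMF, rt; then AcOH/THF/H2O, rt
Reagents that add atoms: tert-butyldimethylsilyl chloride, CC(C)(C)[Si](C)(C)Cl
Why: Silylation covers both acidic hydroxyls, and the silyl ester is hydrolysed far faster than the aryl silyl ether, so the phenol alone stays protected; this is a standard protection of a hydroxybenzoic acid.

Step 6
Reactants: 9 (2Z,6Z,9R,10R)-9-hydroxy-3,7-dimethyl-10-(propan-2-yl)cyclodeca-2,6-dien-1-one; 12 4-{[tert-butyl(dimethyl)silyl]oxy}-3-methoxybenzoic acid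
Product: 13 (1R,3Z,7Z,10R)-3,7-dimethyl-9-oxo-10-(propan-2-yl)cyclodeca-3,7-dien-1-yl 4-{[tert-butyl(dimethyl)silyl]oxy}-3-methoxybenzoate
Conditions: EDC·HCl, DMAP (cat.), CH2Cl2, 0 °C → rt
Reagents that add atoms: none
Why: Steglich esterification of the secondary C1 alcohol; no stereocentre is touched, and the cold, nearly neutral medium should avoid retro-aldol cleavage of 9 and E1cB loss of the new β-acyloxy group from 13.

Step 7
Reactants: 13 (1R,3Z,7Z,10R)-3,7-dimethyl-9-oxo-10-(propan-2-yl)cyclodeca-3,7-dien-1-yl 4-{[tert-butyl(dimethyl)silyl]oxy}-3-methoxybenzoate
Product: 14 (1R,3Z,7Z,9S,10S)-9-hydroxy-3,7-dimethyl-10-(propan-2-yl)cyclodeca-3,7-dien-1-yl 4-{[tert-butyl(dimethyl)silyl]oxy}-3-methoxybenzoate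
Conditions: (S)-1-methyl-3,3-diphenyltetrahydro-1H,3H-pyrrolo[1,2-c][1,3,2]oxazaborole [(S)-Me-CBS], catecholborane, toluene, −78 °C; MeOH quench; cold pH 9 carbonate wash
Reagents that add atoms: none
Why: Corey–Bakshi–Shibata reduction: the oxazaborolidine with catecholborane reduces the enone carbonyl 1,2 at −78 °C and should leave the ester, the aryl silyl ether and the trisubstituted alkenes alone. With the alkenyl flank C8 acting as the large group, as is usual for conjugated enones, the (S)-catalyst should deliver hydride to the Re face of C9 and set C9 (S), syn to the C1 oxygen; the catalyst and not the ring is meant to decide the face.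

Step 8
Reactants: 14 (1R,3Z,7Z,9S,10S)-9-hydroxy-3,7-dimethyl-10-(propan-2-yl)cyclodeca-3,7-dien-1-yl 4-{[tert-butyl(dimethyl)silyl]oxy}-3-methoxybenzoate
Product: 15 (1R,3Z,7Z,9S,10S)-9-hydroxy-3,7-dimethyl-10-(propan-2-yl)cyclodeca-3,7-dien-1-yl 4-hydroxy-3-methoxybenzoate
Conditions: Bu4NF, AcOH (1:1), THF, 0 °C
Reagents that add atoms: none
Why: Fluoride cleavage of an aryl silyl ether; the acetic acid buffer keeps the medium near neutral, so the vanillate should not migrate to the C9 hydroxyl and the allylic alcohol is not ionised.

## Compound list

1 | (1Z,5Z)-1,5-dimethylcycloocta-1,5-diene | C/C1=C/CC/C(C)=C\CC1 | starting material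
2 | (2Z,6Z)-3,7-dimethylcycloocta-2,6-dien-1-one (C1 = target C9, C8 = target C2) | O=C1/C=C(C)\CC/C=C(C)\C1 | intermediate
3 | lithium (1E,3Z,7Z)-3,7-dimethylcycloocta-1,3,7-trien-1-olate | C1/C(C)=C\C(O[Li])=C/C(C)=C\C1 | intermediate (not isolated)
4 | trimethyl{[(1E,3Z,7Z)-3,7-dimethylcycloocta-1,3,7-trien-1-yl]oxy}silane (C1 = target C9, C2 = target C2) | C1/C(C)=C\C(O[Si](C)(C)C)=C/C(C)=C\C1 | intermediate
5 | 3-methylbutanoyl chloride | CC(C)CC(Cl)=O | starting material
6 | isopropylketene (3-methylbut-1-en-1-one) | CC(C)C=C=O | intermediate (not isolated)
7 | (2Z,6Z)-3,7-dimethyl-10-(propan-2-yl)-1-[(trimethylsilyl)oxy]bicyclo[6.2.0]deca-2,6-dien-9-one, cis-fused, racemic, both epimers at the isopropyl carbon | O=C1C(C(C)C)C2(O[Si](C)(C)C)/C=C(C)\CC/C=C(C)\C12 | intermediate (not isolated)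
8 | (4Z,8Z)-5,9-dimethyl-2-(propan-2-yl)cyclodeca-4,8-diene-1,3-dione (ketones at target C1 and C9; C10 labile) | O=C1C/C(C)=C\CC/C(C)=C\C(=O)C1C(C)C | intermediate
9 | (2Z,6Z,9R,10R)-9-hydroxy-3,7-dimethyl-10-(propan-2-yl)cyclodeca-2,6-dien-1-one (hydroxyl on target C1, ketone at target C9) | O[C@@H]1C/C(C)=C\CC/C(C)=C\C(=O)[C@@H]1C(C)C | intermediate
10 | 4-hydroxy-3-methoxybenzoic acid (vanillic acid) | COc1cc(C(=O)O)ccc1O | starting material
11 | tert-butyl(dimethyl)silyl 4-{[tert-butyl(dimethyl)silyl]oxy}-3-methoxybenzoate | COc1cc(C(=O)O[Si](C)(C)C(C)(C)C)ccc1O[Si](C)(C)C(C)(C)C | intermediate (not isolated)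
12 | 4-{[tert-butyl(dimethyl)silyl]oxy}-3-methoxybenzoic acid | COc1cc(C(=O)O)ccc1O[Si](C)(C)C(C)(C)C | intermediate
13 | (1R,3Z,7Z,10R)-3,7-dimethyl-9-oxo-10-(propan-2-yl)cyclodeca-3,7-dien-1-yl 4-{[tert-butyl(dimethyl)silyl]oxy}-3-methoxybenzoate | COc1cc(C(=O)O[C@@H]2C/C(C)=C\CC/C(C)=C\C(=O)[C@@H]2C(C)C)ccc1O[Si](C)(C)C(C)(C)C | intermediate
14 | (1R,3Z,7Z,9S,10S)-9-hydroxy-3,7-dimethyl-10-(propan-2-yl)cyclodeca-3,7-dien-1-yl 4-{[tert-butyl(dimethyl)silyl]oxy}-3-methoxybenzoate | COc1cc(C(=O)O[C@@H]2C/C(C)=C\CC/C(C)=C\[C@H](O)[C@@H]2C(C)C)ccc1O[Si](C)(C)C(C)(C)C | intermediate
15 | (1R,3Z,7Z,9S,10S)-9-hydroxy-3,7-dimethyl-10-(propan-2-yl)cyclodeca-3,7-dien-1-yl 4-hydroxy-3-methoxybenzoate | COc1cc(C(=O)O[C@@H]2C/C(C)=C\CC/C(C)=C\[C@H](O)[C@@H]2C(C)C)ccc1O | target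

## Step count and risks

Total step count: 8. Longest linear sequence: 7 (steps 1, 2, 3, 4, 6, 7, 8); step 5 is a one-step side branch.

**Step 3 (key step, no direct precedent).**
- Most likely failure: ketene dimerisation outruns cycloaddition, because a monoalkylketene is a much weaker electrophile than the haloketenes used in the known reaction.
- Further failure modes: attack at the vinylogous C4, and silyl transfer within the zwitterion, which would give simple C-acylation without ring closure.
- Fallback in known chemistry, from **4**: chloro(isopropyl)ketene F1 is generated from 2-chloro-3-methylbutanoyl chloride (a purchasable reagent, otherwise one step from the acid) and Et3N. It is a haloketene of the class known to add to silyl enol ethers and should give the chlorinated siloxycyclobutanone F2. Zinc dust in acetic acid removes the chlorine to give **7**, now isolated. Bu4NF opens **7** to **8**, where the route is rejoined.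

**Step 1.**
- Most likely failure: hydrogen abstraction at the methylene next to the methyl-bearing alkene carbon, giving the 2-methyl enone, and a second oxidation at the remote alkene or at the doubly activated methylene of **2**.
- Fallback, from **1**: monoepoxidation with mCPBA gives the epoxide F3. Sodium phenylselenide (NaSePh, from PhSeSePh and NaBH4) opens it at the less substituted carbon to the hydroxy selenide F4. H2O2 oxidation and syn elimination away from the carbinol give the tertiary allylic alcohol F5. Pyridinium chlorochromate, [C5H5NH][CrO3Cl], then effects the Babler–Dauben oxidative 1,3-transposition to **2**. The regiochemistry is fixed by the sequence and not by C–H selectivity.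

**Step 4.**
- Most likely failure: no panel enzyme accepts the bulky, partly enolised ten-membered dione, or reduction occurs at C9 or with the wrong diastereoselectivity.
- Fallback, from **8**: NaBH4 in CH2Cl2/MeOH at −78 °C reduces the unconjugated ketone chemoselectively; the racemic 1,10-cis ketol F6 is separated from its trans isomer. Lipase-catalysed acetylation (Burkholderia cepacia lipase, vinyl acetate) should, by the empirical size rule for secondary alcohols, acylate the (1R) enantiomer to the acetate F7. The same lipase in pH 7 buffer hydrolyses F7 to **9**. This replaces a dynamic reduction by a classical kinetic resolution, at the cost of half the material.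

**Step 7.**
- Most likely failure: poor or reversed facial selectivity. Both flanks of the C9 carbonyl are bulky (a ring alkene on one side, the doubly branched C10 on the other), so the usual large/small assignment may not hold, and the conformational bias of the ring may override the catalyst.
- Fallback, from **13**: if the ring bias delivers the 9R epimer, it is used. Luche reduction (NaBH4, CeCl3·7H2O, MeOH, −78 °C) gives the C9 epimer F8. Mitsunobu inversion with chloroacetic acid (PPh3, diisopropyl azodicarboxylate) gives the 9S chloroacetate F9. Thiourea with NaHCO3 in ethanol removes the chloroacetyl group selectively and returns **14**.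

## Further compounds

F1 | step 3 | chloro(isopropyl)ketene (2-chloro-3-methylbut-1-en-1-one) | CC(C)C(Cl)=C=O
F2 | step 3 | (2Z,6Z)-10-chloro-3,7-dimethyl-10-(propan-2-yl)-1-[(trimethylsilyl)oxy]bicyclo[6.2.0]deca-2,6-dien-9-one, cis-fused, racemic | O=C1C(Cl)(C(C)C)C2(O[Si](C)(C)C)/C=C(C)\CC/C=C(C)\C12
F3 | step 1 | (4Z)-1,5-dimethyl-9-oxabicyclo[6.1.0]non-4-ene, racemic | CC12CC/C=C(C)\CCC1O2
F4 | step 1 | (4Z)-1,5-dimethyl-8-(phenylselanyl)cyclooct-4-en-1-ol, trans, racemic | CC1(O)CC/C=C(C)\CCC1[Se]c1ccccc1
F5 | step 1 | (2Z,5Z)-1,5-dimethylcycloocta-2,5-dien-1-ol, racemic | CC1(O)/C=C\C/C(C)=C\CC1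
F6 | step 4 | racemic 1,10-cis ketol (racemate of 9; relative configuration shown) | O[C@@H]1C/C(C)=C\CC/C(C)=C\C(=O)[C@@H]1C(C)C
F7 | step 4 | acetate of 9 at the target C1 oxygen | CC(=O)O[C@@H]1C/C(C)=C\CC/C(C)=C\C(=O)[C@@H]1C(C)C
F8 | step 7 | C9 epimer of 14 (1R,9R,10S) | COc1cc(C(=O)O[C@@H]2C/C(C)=C\CC/C(C)=C\[C@@H](O)[C@@H]2C(C)C)ccc1O[Si](C)(C)C(C)(C)C
F9 | step 7 | C9 chloroacetate of 14 (C9 configured as in 14) | COc1cc(C(=O)O[C@@H]2C/C(C)=C\CC/C(C)=C\[C@H](OC(=O)CCl)[C@@H]2C(C)C)ccc1O[Si](C)(C)C(C)(C)C
A1 | alternative 1 | (3Z,7Z,9S,10E)-9-{[tert-butyl(dimethyl)silyl]oxy}-3,7,11-trimethyl-12-(tributylstannyl)dodeca-3,7,10-trienal | O=CC/C(C)=C\CC/C(C)=C\[C@H](O[Si](C)(C)C(C)(C)C)/C=C(\C)C[Sn](CCCC)(CCCC)CCCC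
A2 | alternative 1 | (1R,3Z,7Z,9S,10R)-9-{[tert-butyl(dimethyl)silyl]oxy}-3,7-dimethyl-10-(prop-1-en-2-yl)cyclodeca-3,7-dien-1-ol | O[C@@H]1C/C(C)=C\CC/C(C)=C\[C@H](O[Si](C)(C)C(C)(C)C)[C@@H]1C(C)=C
A3 | alternative 2 | (3E,5R,7Z,11Z)-5-[(4-methoxyphenyl)methoxy]-3,7,11-trimethyl-1-oxacyclotrideca-3,7,11-triene | COc1ccc(CO[C@@H]2C/C(C)=C\CC/C(C)=C\COC/C(C)=C/2)cc1
A4 | alternative 2 | (1S,2Z,6Z,9R,10S)-9-[(4-methoxyphenyl)methoxy]-3,7-dimethyl-10-(prop-1-en-2-yl)cyclodeca-2,6-dien-1-ol | COc1ccc(CO[C@@H]2C/C(C)=C\CC/C(C)=C\[C@H](O)[C@@H]2C(C)=C)cc1
A5 | alternative 3 | trans-fused hydroazulene hydroxy mesylate (target numbering: C3–C9 bond intact, C9 tertiary alcohol, C3 angular methyl, C4 mesylate trans to that methyl, C7=C8 alkene, C1 para-methoxybenzyl ether, C10 isopropyl) | COc1ccc(CO[C@@H]2C[C@]3(C)[C@H](OS(C)(=O)=O)CC/C(C)=C\[C@@]3(O)[C@@H]2C(C)C)cc1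
A6 | alternative 3 | (2Z,6Z,9R,10R)-9-[(4-methoxyphenyl)methoxy]-3,7-dimethyl-10-(propan-2-yl)cyclodeca-2,6-dien-1-one | COc1ccc(CO[C@@H]2C/C(C)=C\CC/C(C)=C\C(=O)[C@@H]2C(C)C)cc1
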